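The ten-membered carbocycle is opened at C1–C2, the seam between the epoxide CH (C1) and the neighbouring ring CH2 (C2). Before epoxidation C1 is the vinylic CH of the (E)-C1=C10 olefin, so this bond is an sp2–sp3 junction. An intramolecular alkyl–alkenyl Negishi coupling closes the ring in one operation and carries both preset olefin geometries (C2/C14 cis on C1=C10, C3/C6 cis on C4=C5) into it unchanged. The precursor is an open-chain diiodide: a (Z)-β-iodo Baylis–Hillman unit and a 2-(2-iodoethyl)enoate hung on the C7 stereocentre. Sharpless epoxidation and two acylations follow.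

Key step: step 10

Remark on numbering (germacrane type): C1 epoxide CH, C2 and C3 ring CH2, C4 ester-bearing olefin carbon, C5 olefin CH, C6 CH2, C7 CH(isopropenyl), C8 CH2, C9 CH(OAc), C10 quaternary epoxide carbon, C14 the CH2O on C10, C15 the ester carbonyl carbon.
Remark on the chemistry: the acyl stereocentre in the given structure is (R). (R)-2-Methylbutanoic acid 23, ylide 13 and borate 2 are taken as catalogue compounds.

Step 1
Reactants: 1 5,6-dihydro-2H-pyran-2-one; 2 potassium isopropenyltrifluoroborate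
Product: 3 (R)-4-(prop-1-en-2-yl)oxan-2-one
Conditions: [Rh(cod)2]PF6 (3 mol%), (R)-BINAP (3.3 mol%), toluene/H2O 20:1, 100 °C
Reagents that add atoms: none
Why: Hayashi–Miyaura-type rhodium-catalysed asymmetric 1,4-addition of an alkenylboron reagent to an unsaturated lactone; the (R)-BINAP–rhodium alkenyl species selects the olefin face and sets C7, and the lactone keeps the two C7 arms at different oxidation levels.

Step 2
Reactants: 3 (R)-4-(prop-1-en-2-yl)oxan-2-one; 4 N,O-dimethylhydroxylamine hydrochloride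
Product: 6 (R)-5-hydroxy-N-methoxy-N-methyl-3-(prop-1-en-2-yl)pentanamide, via chloromagnesium amide 5 (not isolated)
Conditions: 4, i-PrMgCl, THF, −20 °C; then 3, −20 to 0 °C; aq NH4Cl
Reagents that add atoms: none
Why: Aminolysis of the lactone by a magnesium amide (Weinreb amide synthesis) frees the C9 alcohol and stores C5 as a latent aldehyde; C7 is untouched.

Step 3
Reactants: 6 (R)-5-hydroxy-N-methoxy-N-methyl-3-(prop-1-en-2-yl)pentanamide
Product: 7 (R)-N-methoxy-N-methyl-5-oxo-3-(prop-1-en-2-yl)pentanamide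
Conditions: Dess–Martin periodinane, CH2Cl2, 0 °C to rt
Reagents that add atoms: none
Why: Dess–Martin oxidation of a primary alcohol stops at the aldehyde under neutral conditions that leave the amide, the isopropenyl group and C7 alone.

Step 4
Reactants: 7 (R)-N-methoxy-N-methyl-5-oxo-3-(prop-1-en-2-yl)pentanamide; 8 methyl propiolate
Product: 11 methyl (Z)-2-[(1S,3R)-1-hydroxy-5-[methoxy(methyl)amino]-5-oxo-3-(prop-1-en-2-yl)pentyl]-3-iodoacrylate, via silyl allenolate 9 (not isolated), via trimethylsilyl ether 10 (not isolated)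
Conditions: TMSI, oxazaborolidinium triflimide from (R)-α,α-diphenylprolinol, o-tolylboronic acid and HNTf2 (20 mol%), CH2Cl2, −78 °C; then 1 M HCl, THF
Reagents that add atoms: iodotrimethylsilane C[Si](C)(C)I
Why: Catalytic asymmetric β-iodo Morita–Baylis–Hillman (three-component halo-aldol) reaction. TMSI adds to the ynoate, and the β-iodo allenolate attacks the catalyst-bound aldehyde on its open Re face to set (S)-C9. Kinetic protonation-free C–C bond formation at −78 °C should give the (Z)-iodoacrylate (iodine cis to C14).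

Step 5
Reactants: 11 methyl (Z)-2-[(1S,3R)-1-hydroxy-5-[methoxy(methyl)amino]-5-oxo-3-(prop-1-en-2-yl)pentyl]-3-iodoacrylate
Product: 12 (3R,5S,6E)-5-hydroxy-6-(hydroxymethyl)-7-iodo-3-(prop-1-en-2-yl)hept-6-enal (drawn as the open hydroxy aldehyde)
Conditions: DIBAL-H (excess), CH2Cl2, −78 °C; aq Rochelle salt
Reagents that add atoms: none
Why: In one DIBAL-H reduction the conjugated C14 ester goes to the allylic alcohol. The Weinreb amide stops at the aldehyde through its stable aluminium chelate, and the alkenyl iodide and both stereocentres are spectators.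

Step 6
Reactants: 12 (3R,5S,6E)-5-hydroxy-6-(hydroxymethyl)-7-iodo-3-(prop-1-en-2-yl)hept-6-enal; 13 3-(triphenyl-λ5-phosphanylidene)oxolan-2-one
Product: 14 (3E)-3-[(3S,5S,6E)-5-hydroxy-6-(hydroxymethyl)-7-iodo-3-(prop-1-en-2-yl)hept-6-en-1-ylidene]oxolan-2-one
Conditions: toluene, 70 °C
Reagents that add atoms: none
Why: Wittig olefination with a lactone-stabilised ylide brings in C2, C3, C4 and C15 at once. It should give the (E)-alkylidene lactone (C6 anti to C15, hence C3/C6 cis as in the target); the neutral medium disfavours oxa-Michael closure by the C9 hydroxy group.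

Step 7
Reactants: 14 (3E)-3-[(3S,5S,6E)-5-hydroxy-6-(hydroxymethyl)-7-iodo-3-(prop-1-en-2-yl)hept-6-en-1-ylidene]oxolan-2-one
Product: 15 9,14-bis(tert-butyldimethylsilyl) ether of 14
Conditions: TBSOTf, 2,6-lutidine, CH2Cl2, −78 to 0 °C
Reagents that add atoms: tert-butyldimethylsilyl triflate CC(C)(C)[Si](C)(C)OS(=O)(=O)C(F)(F)F
Why: Silyl ether formation with the triflate covers the primary and the hindered secondary allylic alcohol in one operation, with groups that survive hydroxide, iodination and organozinc chemistry.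

Step 8
Reactants: 15 9,14-bis(tert-butyldimethylsilyl) ether of 14
Product: 17 methyl (2E,5S,7S,8E)-7-(tert-butyldimethylsilyloxy)-8-(tert-butyldimethylsilyloxymethyl)-2-(2-hydroxyethyl)-9-iodo-5-(prop-1-en-2-yl)nona-2,8-dienoate, via potassium carboxylate 16 (not isolated)
Conditions: KOH (1.1 equiv), THF/MeOH/H2O, 0 °C to rt; evaporate; MeI, DMF, rt; used crude
Reagents that add atoms: potassium hydroxide [K+].[OH-]; iodomethane CI
Why: Saponification of the butyrolactone, then SN2 O-methylation of the carboxylate under non-equilibrating conditions, unmasks the C15 methyl ester and the C2 alcohol without touching the olefin geometry.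

Step 9
Reactants: 17 methyl (2E,5S,7S,8E)-7-(tert-butyldimethylsilyloxy)-8-(tert-butyldimethylsilyloxymethyl)-2-(2-hydroxyethyl)-9-iodo-5-(prop-1-en-2-yl)nona-2,8-dienoate
Product: 18 methyl (2E,5S,7S,8E)-7-(tert-butyldimethylsilyloxy)-8-(tert-butyldimethylsilyloxymethyl)-9-iodo-2-(2-iodoethyl)-5-(prop-1-en-2-yl)nona-2,8-dienoate
Conditions: PPh3, imidazole, I2, CH2Cl2, 0 °C
Reagents that add atoms: iodine II
Why: In the Appel iodination of the only free (primary) alcohol, fast iodide displacement of the alkoxyphosphonium ion should outrun relactonisation.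

Step 10
Reactants: 18 methyl (2E,5S,7S,8E)-7-(tert-butyldimethylsilyloxy)-8-(tert-butyldimethylsilyloxymethyl)-9-iodo-2-(2-iodoethyl)-5-(prop-1-en-2-yl)nona-2,8-dienoate
Product: 20 methyl (7S,9S,1(10)E,4E)-9,14-bis(tert-butyldimethylsilyloxy)germacra-1(10),4,11(12)-trien-15-oate, via alkylzinc iodide 19 (not isolated)
Conditions: Zn dust, LiCl, THF, 30 °C; decant; add over 16 h to PdCl2(dppf) (10 mol%), THF/NMP 4:1, 45 °C, final 1 mM
Reagents that add atoms: none
Why: Zinc inserts chemoselectively into the primary sp3 C2–I bond (the alkenyl C1–I bond is inert to zinc dust at this temperature, and the C15 ester chelates and stabilises alkylzinc 19); zerovalent palladium then adds oxidatively to the alkenyl iodide with retention, intramolecular transmetalation gives an eleven-membered palladacycle, and reductive elimination forges C1–C2. The closest known reaction type is the Negishi coupling of primary alkylzinc iodides with alkenyl iodides, whose ring-closing relatives (macrocyclic sp3–sp2 palladium couplings such as the B-alkyl Suzuki closure) build strained trisubstituted cycloalkenes. The single ring closed is the ten-membered carbocycle, formed end to end with both olefins endocyclic. No stereocentre is created: the (E)-C1=C10 geometry (C2 takes the place of iodine, cis to C14) is controlled by the stereoretentive coupling, and C4=C5, C7 and C9 are spectators. The step needs ring closure to beat oligomerisation and protodezincation, which is served by pseudo-high dilution (slow addition of 19), by the turn imposed by the C3/C6-cis enoate and by the buttressing substituents on C7, C9 and C10. Silyl ethers rather than the final allylic esters are carried at C9 and C14 so that no π-allylpalladium pathway competes.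

Step 11
Reactants: 20 methyl (7S,9S,1(10)E,4E)-9,14-bis(tert-butyldimethylsilyloxy)germacra-1(10),4,11(12)-trien-15-oate
Product: 21 methyl (7S,9S,1(10)E,4E)-9-(tert-butyldimethylsilyloxy)-14-hydroxygermacra-1(10),4,11(12)-trien-15-oate
Conditions: HF·pyridine, excess pyridine, THF, 0 °C
Reagents that add atoms: none
Why: In this rate-selective fluoride desilylation the unhindered primary allylic silyl ether falls well before the secondary one flanked by C10, and the buffered medium avoids acid-induced transannular cyclisation of the 1,5-diene.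

Step 12
Reactants: 21 methyl (7S,9S,1(10)E,4E)-9-(tert-butyldimethylsilyloxy)-14-hydroxygermacra-1(10),4,11(12)-trien-15-oate
Product: 22 methyl (1R,7S,9S,10S,4E)-9-(tert-butyldimethylsilyloxy)-1,10-epoxy-14-hydroxygermacra-4,11(12)-dien-15-oate
Conditions: Ti(OiPr)4 (20 mol%), L-(+)-diethyl tartrate (24 mol%), t-BuOOH (decane), 4 Å MS, CH2Cl2, −20 °C
Reagents that add atoms: tert-butyl hydroperoxide CC(C)(C)OO
Why: Katsuki–Sharpless asymmetric epoxidation. Binding through the C14 hydroxy group restricts oxidation to C1=C10 (enoate and isopropenyl untouched). L-(+)-Tartrate, which gives (2S,3R)-epoxy alcohols from 3-cis-substituted allylic alcohols, sets (1R,10S) by reagent control, and syn addition to the (E)-olefin gives the trans-epoxide.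

Step 13
Reactants: 22 methyl (1R,7S,9S,10S,4E)-9-(tert-butyldimethylsilyloxy)-1,10-epoxy-14-hydroxygermacra-4,11(12)-dien-15-oate; 23 (R)-2-methylbutanoic acid
Product: 24 methyl (1R,7S,9S,10S,4E)-9-(tert-butyldimethylsilyloxy)-1,10-epoxy-14-[(2R)-2-methylbutanoyloxy]germacra-4,11(12)-dien-15-oate
Conditions: DIC, DMAP (cat.), CH2Cl2, 0 °C
Reagents that add atoms: none
Why: Steglich esterification of the only free alcohol; the acyl stereocentre comes from 23 and should be kept by low temperature and catalytic DMAP.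

Step 14
Reactants: 24 methyl (1R,7S,9S,10S,4E)-9-(tert-butyldimethylsilyloxy)-1,10-epoxy-14-[(2R)-2-methylbutanoyloxy]germacra-4,11(12)-dien-15-oate
Product: 26 target CNP0352790.1, via C9 alcohol 25 (not isolated)
Conditions: TBAF/AcOH 1:1, THF, rt; then Ac2O, pyridine, DMAP, 0 °C to rt
Reagents that add atoms: acetic anhydride CC(=O)OC(C)=O
Why: Buffered fluoride desilylation keeps the C9 alkoxide concentration low, so that neither Payne rearrangement nor C14-to-C9 acyl migration sets in. Acetylation in the same flask installs the C9 acetate with retention.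

Compound list
1 | 5,6-dihydro-2H-pyran-2-one | O=C1C=CCCO1 | starting material
2 | potassium isopropenyltrifluoroborate | C=C(C)[B-](F)(F)F.[K+] | starting material
3 | (R)-4-(prop-1-en-2-yl)oxan-2-one | C=C(C)[C@@H]1CCOC(=O)C1 | intermediate
4 | N,O-dimethylhydroxylamine hydrochloride | CNOC.Cl | starting material
5 | chloromagnesium N-methoxy-N-methylamide | CON(C)[Mg]Cl | intermediate
6 | (R)-5-hydroxy-N-methoxy-N-methyl-3-(prop-1-en-2-yl)pentanamide | C=C(C)[C@H](CCO)CC(=O)N(C)OC | intermediate
7 | (R)-N-methoxy-N-methyl-5-oxo-3-(prop-1-en-2-yl)pentanamide | C=C(C)[C@H](CC=O)CC(=O)N(C)OC | intermediate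
8 | methyl propiolate | C#CC(=O)OC | starting material
9 | 1-iodo-3-methoxy-3-(trimethylsilyloxy)allene | IC=C=C(OC)O[Si](C)(C)C | intermediate
10 | O-trimethylsilyl ether of 11 | C=C(C)[C@H](C[C@H](O[Si](C)(C)C)/C(=C/I)C(=O)OC)CC(=O)N(C)OC | intermediate
11 | methyl (Z)-2-[(1S,3R)-1-hydroxy-5-[methoxy(methyl)amino]-5-oxo-3-(prop-1-en-2-yl)pentyl]-3-iodoacrylate | C=C(C)[C@H](C[C@H](O)/C(=C/I)C(=O)OC)CC(=O)N(C)OC | intermediate
12 | (3R,5S,6E)-5-hydroxy-6-(hydroxymethyl)-7-iodo-3-(prop-1-en-2-yl)hept-6-enal | C=C(C)[C@H](C[C@H](O)/C(=C/I)CO)CC=O | intermediate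
13 | 3-(triphenyl-λ5-phosphanylidene)oxolan-2-one | O=C1OCCC1=P(c1ccccc1)(c1ccccc1)c1ccccc1 | starting material
14 | (3E)-3-[(3S,5S,6E)-5-hydroxy-6-(hydroxymethyl)-7-iodo-3-(prop-1-en-2-yl)hept-6-en-1-ylidene]oxolan-2-one | C=C(C)[C@H](C[C@H](O)/C(=C/I)CO)C/C=C1\CCOC1=O | intermediate
15 | 9,14-bis(tert-butyldimethylsilyl) ether of 14 | C=C(C)[C@H](C[C@H](O[Si](C)(C)C(C)(C)C)/C(=C/I)CO[Si](C)(C)C(C)(C)C)C/C=C1\CCOC1=O | intermediate
16 | potassium carboxylate from ring opening of 15 (free C2 alcohol) | C=C(C)[C@H](C[C@H](O[Si](C)(C)C(C)(C)C)/C(=C/I)CO[Si](C)(C)C(C)(C)C)C/C=C(\CCO)C(=O)[O-].[K+] | intermediate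
17 | methyl (2E,5S,7S,8E)-7-(tert-butyldimethylsilyloxy)-8-(tert-butyldimethylsilyloxymethyl)-2-(2-hydroxyethyl)-9-iodo-5-(prop-1-en-2-yl)nona-2,8-dienoate | C=C(C)[C@H](C[C@H](O[Si](C)(C)C(C)(C)C)/C(=C/I)CO[Si](C)(C)C(C)(C)C)C/C=C(\CCO)C(=O)OC | intermediate
18 | methyl (2E,5S,7S,8E)-7-(tert-butyldimethylsilyloxy)-8-(tert-butyldimethylsilyloxymethyl)-9-iodo-2-(2-iodoethyl)-5-(prop-1-en-2-yl)nona-2,8-dienoate | C=C(C)[C@H](C[C@H](O[Si](C)(C)C(C)(C)C)/C(=C/I)CO[Si](C)(C)C(C)(C)C)C/C=C(\CCI)C(=O)OC | intermediate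
19 | alkylzinc iodide from 18 (zinc at C2, alkenyl iodide intact) | C=C(C)[C@H](C[C@H](O[Si](C)(C)C(C)(C)C)/C(=C/I)CO[Si](C)(C)C(C)(C)C)C/C=C(\CC[Zn]I)C(=O)OC | intermediate
20 | methyl (7S,9S,1(10)E,4E)-9,14-bis(tert-butyldimethylsilyloxy)germacra-1(10),4,11(12)-trien-15-oate (C2/C9 trans on C1=C10; C3/C6 cis on C4=C5) | C=C(C)[C@H]1C/C=C(/C(=O)OC)CC/C=C(\CO[Si](C)(C)C(C)(C)C)[C@@H](O[Si](C)(C)C(C)(C)C)C1 | intermediate
21 | methyl (7S,9S,1(10)E,4E)-9-(tert-butyldimethylsilyloxy)-14-hydroxygermacra-1(10),4,11(12)-trien-15-oate | C=C(C)[C@H]1C/C=C(/C(=O)OC)CC/C=C(\CO)[C@@H](O[Si](C)(C)C(C)(C)C)C1 | intermediate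
22 | methyl (1R,7S,9S,10S,4E)-9-(tert-butyldimethylsilyloxy)-1,10-epoxy-14-hydroxygermacra-4,11(12)-dien-15-oate | C=C(C)[C@H]1C/C=C(/C(=O)OC)CC[C@H]2O[C@]2(CO)[C@@H](O[Si](C)(C)C(C)(C)C)C1 | intermediate
23 | (R)-2-methylbutanoic acid | CC[C@@H](C)C(=O)O | starting material
24 | methyl (1R,7S,9S,10S,4E)-9-(tert-butyldimethylsilyloxy)-1,10-epoxy-14-[(2R)-2-methylbutanoyloxy]germacra-4,11(12)-dien-15-oate | C=C(C)[C@H]1C/C=C(/C(=O)OC)CC[C@H]2O[C@]2(COC(=O)[C@H](C)CC)[C@@H](O[Si](C)(C)C(C)(C)C)C1 | intermediate
25 | C9 alcohol: 24 without the silyl group, all centres arranged as in 26 | C=C(C)[C@H]1C/C=C(/C(=O)OC)CC[C@H]2O[C@]2(COC(=O)[C@H](C)CC)[C@@H](O)C1 | intermediate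
26 | CNP0352790.1: methyl (1R,7S,9S,10S,4E)-9-acetoxy-1,10-epoxy-14-[(2R)-2-methylbutanoyloxy]germacra-4,11(12)-dien-15-oate | C=C(C)[C@H]1C/C=C(/C(=O)OC)CC[C@H]2O[C@]2(COC(=O)[C@H](C)CC)[C@@H](OC(C)=O)C1 | target

Total step count: 14. Longest linear sequence: 14 steps (from 1).

Steps most likely to fail

Step 10. Intermolecular coupling, oligomerisation and protodezincation may outrun closure because the eleven-membered palladacycle has to build up the transannular strain of the (E,Z)-cyclodecadiene. The fallback sets out from 17 and closes the same bond with a carbonyl electrophile instead of an organozinc.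
- Dess–Martin oxidation of 17 gives the C2 aldehyde F1.
- A Nozaki–Hiyama–Kishi reaction (CrCl2, catalytic NiCl2, DMSO/THF, high dilution) adds the alkenylchromium at C1 to the aldehyde and gives the ring allylic alcohol F2 as a C2 epimer mixture.
- 1,1'-Thiocarbonyldiimidazole converts it into the thiocarbonylimidazolide F3.
- Barton–McCombie reduction (Bu3SnH, AIBN, toluene, 80 °C) removes the oxygen. Hydrogen transfer to the less hindered C2 end of the allyl radical should return the route at 20.

Step 12. Turnover may be slow and facial selection poor. The C2 chain is cis to the carbinol carbon, the C9 silyl ether may be mismatched with the tartrate, and each ring conformer exposes only one olefin face. The fallback sets out from 20 and replaces hydroxy-directed oxidation by an undirected, ketone-catalysed one at the very end.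
- TBAF/AcOH removes both silyl groups to give the diol F4.
- DIC/DMAP with 23 at −20 °C acylates the primary alcohol to the monoester F5.
- Ac2O/pyridine gives the diester triene F6.
- Shi epoxidation follows (D-fructose-derived ketone, Oxone, K2CO3 buffer, MeCN/dimethoxymethane/H2O, 0 °C). Its spiro transition state favours trans-trisubstituted olefins over 1,1-disubstituted ones and ignores the enoate.
- It should oxidise C1=C10 from the required face and come back to the route at 26.

Step 4. The Lewis-basic Weinreb amide may sequester the cationic boron catalyst, so that uncatalysed addition erodes control at C9. The fallback sets out from 7 and sets C9 by reduction instead of by C–C bond formation.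
- MgI2-promoted coupling with 8 (CH2Cl2, 0 °C) gives the (Z)-iodoacrylate as a C9 epimer mixture F7.
- Dess–Martin oxidation gives the β-iodo enone F8.
- Corey–Bakshi–Shibata reduction follows ((R)-2-methyl-CBS-oxazaborolidine, catecholborane, toluene, −78 °C; alkenyl as the large group). It should deliver the (S)-alcohol and come back to the route at 11.

Further compounds
F1 | step 10 | methyl (2E,5S,7S,8E)-7-(tert-butyldimethylsilyloxy)-8-(tert-butyldimethylsilyloxymethyl)-9-iodo-2-(2-oxoethyl)-5-(prop-1-en-2-yl)nona-2,8-dienoate | C=C(C)[C@H](C[C@H](O[Si](C)(C)C(C)(C)C)/C(=C/I)CO[Si](C)(C)C(C)(C)C)C/C=C(\CC=O)C(=O)OC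
F2 | step 10 | 2-hydroxy derivative of 20 (C2 epimers) | C=C(C)[C@H]1C/C=C(/C(=O)OC)CC(O)/C=C(\CO[Si](C)(C)C(C)(C)C)[C@@H](O[Si](C)(C)C(C)(C)C)C1
F3 | step 10 | O-(imidazol-1-ylthiocarbonyl) derivative of F2 | C=C(C)[C@H]1C/C=C(/C(=O)OC)CC(OC(=S)n2ccnc2)/C=C(\CO[Si](C)(C)C(C)(C)C)[C@@H](O[Si](C)(C)C(C)(C)C)C1
F4 | step 12 | methyl (7S,9S,1(10)E,4E)-9,14-dihydroxygermacra-1(10),4,11(12)-trien-15-oate | C=C(C)[C@H]1C/C=C(/C(=O)OC)CC/C=C(\CO)[C@@H](O)C1
F5 | step 12 | 14-[(2R)-2-methylbutanoate] of F4 | C=C(C)[C@H]1C/C=C(/C(=O)OC)CC/C=C(\COC(=O)[C@H](C)CC)[C@@H](O)C1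
F6 | step 12 | 9-acetate 14-[(2R)-2-methylbutanoate] of F4 | C=C(C)[C@H]1C/C=C(/C(=O)OC)CC/C=C(\COC(=O)[C@H](C)CC)[C@@H](OC(C)=O)C1
F7 | step 4 | C9 epimer mixture of 11 | C=C(C)[C@H](CC(O)/C(=C/I)C(=O)OC)CC(=O)N(C)OC
F8 | step 4 | methyl (Z)-3-iodo-2-[(3R)-5-[methoxy(methyl)amino]-5-oxo-3-(prop-1-en-2-yl)pentanoyl]acrylate | C=C(C)[C@H](CC(=O)/C(=C/I)C(=O)OC)CC(=O)N(C)OC
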